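In a one-step world, free monomer simply turns into uncatalysed product, and c(free monomer) halves every 3.73 min. Theta and beta have two more steps: free monomer meets initiator to give a living end and its first unit in a chain, with constant 0.0011 L mol⁻¹ s⁻¹, and each living end then adds free monomer, with constant 2.6 L mol⁻¹ s⁻¹.

- theta: free monomer 0.22 M; initiator 3.3 mM; time 8.0 min
- beta: free monomer 0.22 M; initiator 3.3 mM; time 2.5 min

- which of the two ends with the longer chains by the average number of monomer units in a chain (chains begun, living or dead) ("neither" if they lie within 10%) (theta / beta / neither)
- average number of monomer units in a chain (chains begun, living or dead) at the end, theta
- average number of monomer units in a chain (chains begun, living or dead) at the end, beta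

- the average divides the monomer in chains by the number of chains begun, living and dead together
- run time (theta): 8.0 min

I count turnovers. A living end adds units at its constant times c(free monomer), so over a run it adds that constant times the area under c(free monomer) against time. I let c(free monomer) fall as in the one-step world and call the resulting number the turns, the units added by a living end present from the start: 143 in theta and 68.6 in beta. Theta has 3.20 times the time of beta but 2.08 times the turns.

I test the first-order fall on theta. The same area says about 6.04% of the initiator is used, giving 0.199 mM of living ends. At the end of theta these take free monomer with a first-order constant of 5.19 × 10⁻⁴ s⁻¹, which is smaller than the 0.0031 s⁻¹ of the step to uncatalysed product.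

With c(initiator) down by about 6.04% in theta, I take chains to start in proportion to the same area, so I spread them evenly along the turns. A chain begun first has them all and one begun last has none. By this reckoning the average length (the number-average degree of polymerisation) is one plus half the turns: 72.4 for theta and 35.3 for beta, so I commit to theta.

The forecast says theta, with 70.5 for theta (range 66 to 75) and 35 for beta (33 to 37.5), on the ground of seeing “average length rise roughly in proportion to that exposure”. My figure for theta is higher than its figure, and so is mine for beta.

The simulation gives theta, with 70.5 for theta and 35.3 for beta.

    free monomer + living end → monomer in chains + living end, rate k1*[living end]*[free monomer] (k1 = 2.6 L mol⁻¹ s⁻¹)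
    free monomer + initiator → living end + monomer in chains (k2 = 0.0011 L mol⁻¹ s⁻¹)
    free monomer → uncatalysed product (k3 = 0.0031 s⁻¹)

The difference in time is the main reason for the gap: beta, given the time of theta, goes from 35.3 to 70.5. A neighbour like beta, with 0.55 M of free monomer and the same time, has turns in proportion to its charge, 172, so I expect 87.0. The simulation gives 86.5 for that neighbour.

(Its constants are invented; the run is a simulation.)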